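## The problem

Target 24 is a 5,7-dihydroxyflavone whose ring B is a 2,3-dihydrobenzofuran. Chromone C2 is bonded to benzofuran C5, and the benzofuran carries a 3-methylbut-2-enyl (prenyl) group at C7, a hydroxyl at C3 and a 2-hydroxypropan-2-yl group at C2. The only stereocentres are C2 and C3 of the dihydrofuran, trans and both S. They are remote from the flavone, so they must be set inside the ring B fragment. Within that fragment one centre can control the other: a C3 carbinol can direct epoxidation of a neighbouring trisubstituted alkene, and the epoxide can then be opened with inversion at C2, so only C3 needs absolute control. The C3 hydroxyl is benzylic and the ring oxygen sits on the adjacent aromatic carbon C7a, so acid ionises it to an oxocarbenium-stabilised cation; epimerisation, solvolysis or dehydration to the aromatic benzofuran would follow. The prenyl alkene excludes peracids, OsO4, hydrogenolysis and strong acid once it is in place, and the tertiary alcohol and the phloroglucinol-type phenols must be masked. The pyranone ring C (O1, C2, C3, C4, C4a, C8a) maps onto an ortho-iodophenol (C8a–O1 and C4a–I), one molecule of CO (C4) and the two carbons of a ring B arylalkyne (C3, C2), so ring C can be assembled last from two halves of similar size.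

## Retrosynthesis

Target 24 is traced to 23 and then to 21 by removing protecting groups only (O–Si and O–CH2OMe bonds, no skeletal bond). Methoxymethyl ethers on ring A survive amine, CO and heat; triethylsilyl ethers on the diol survive the same conditions and leave with fluoride. A single treatment with protic acid is avoided because of the ionisable C3 carbinol, so the forward steps must be a non-protic aryl MOM cleavage followed by buffered fluoride.

Flavone 21 is cut at C4a–C4, C4–C3 and O1–C2 into iodophenol 18, CO and alkyne 15. Condensation routes through a ring B aldehyde or acid would need oxidative or acidic cyclodehydration, which the prenyl group and the diol would not tolerate, and a cross-coupling of a preformed 2-halochromone forms only one bond. The carbonylative annulation builds the whole of ring C under basic, non-oxidising conditions and halves the molecule. It must insert CO before alkyne transfer and close the six-membered ring, not the five-membered one, through ynone 19 and enaminone 20.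

Alkyne 15 is cut at the C5–C(sp) bond, through silylalkyne 14, to bromide 12 and trimethylsilylacetylene 13. The bromine para to the ring oxygen is carried from the first step, so no late halogenation next to the prenyl alkene is needed. Bromide 12 is the bis(triethylsilyl) ether of diol 11.

Diol 11 is cut at O1–C2 to the phenoxide 10 of epoxy alcohol 9. Against closure at O1–C7a or C2–C3, this cut leaves an acyclic precursor whose two stereocentres translate directly: the carbinol carbon becomes C3 unchanged, and the oxirane carbon becomes C2 with inversion. The forward step must be a 5-exo opening at the secondary epoxide carbon, and 9 must be the threo isomer to give the trans ring.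

Epoxy alcohol 9 is cut at the epoxide oxygen to allylic alcohol 8. A hydroxyl-directed epoxidation is the only oxidation that distinguishes the allylic alkene from the aryl prenyl alkene, and allylic 1,3-strain from the cis methyl group should give the threo isomer. Alcohol 8 is cut at the carbinol–alkenyl bond to aldehyde 5 and 2-methylprop-1-enylmagnesium bromide 6, used as the zinc reagent 7. This addition is the only step that must set absolute configuration.

Aldehyde 5 is the silyl ether of salicylaldehyde 4, which is cut at the formyl carbon to phenol 3 and then at the prenyl–aryl bond to 4-bromophenol 1 and prenyl bromide 2. Prenylation before formylation leaves a single free ortho position for the formyl group.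

Iodophenol 18 is cut at C–I to 3,5-bis(methoxymethoxy)phenol 17, which comes from phloroglucinol 16. The forward iodination must go ortho to the free hydroxyl.

## Roads not taken

Alternative 1: The O1–C2 bond would be made by a 1,2-shift of the ring oxygen of a chroman. On buffered aqueous solvolysis of the trans-chromanyl mesylate A2, the ring oxygen would displace the C3 mesylate from the rear, the six-membered ring would contract, and water would capture the tertiary cation to give A1.
- Merits: both stereocentres of A2 would come from one catalytic step, since 2,2-dimethylchromenes as a class are excellent substrates for (salen)MnCl-catalysed asymmetric epoxidation. In certainty of absolute configuration this road is better than step 4 of the chosen plan.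
- Weak points: the two hydroxyls of the chroman diol must be differentiated before A2 exists. The shift needs a mesylate anti to the O1–C2 bond and passes through a tertiary cation that can also lose a proton, and the formyl group para to the ring oxygen in A2 deactivates the lone pair that must participate. A1 still lacks the prenyl group and the flavone, so a cross-coupling at the C7 bromide and a multistep flavone construction from the aldehyde would follow, the latter exposing the diol and the prenyl group to oxidants or acid.
- Comparison: against the stronger enantiocontrol, the chosen plan sets a shorter sequence, a ring closure under basic conditions with no cationic intermediate, and a convergent final ring construction.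

Alternative 2: The C2–C3 bond would be cut. Aryloxyacetone A4, which is the O-acetonyl ether of aldehyde 4, would undergo a proline-catalysed intramolecular aldol reaction (5-enolexo). The enamine of the ketone attacks the ortho aldehyde and gives the cis hydroxy ketone A3.
- Merits: one organocatalytic step from an achiral precursor sets both centres, with closer precedent for high enantiomeric excess than the alkenylzinc addition of the chosen plan, and a stereodefined bicycle is reached two steps after 4.
- Weak points: C2 is correct but C3 is the epimer, so an inversion at a hindered benzylic carbinol next to a tertiary alcohol, or an oxidation–reduction detour, is required. A3 is a β-hydroxy ketone with an acidic C2–H and can dehydrate to the aromatic 2-acetylbenzofuran or undergo retro-aldol cleavage under the basic conditions of the methyl addition that must follow.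
- Comparison: the chosen plan gives the trans diol 11 directly and never passes through a β-hydroxy carbonyl compound, which is what it sets against the better-precedented asymmetric step.

Alternative 3: The O1–C7a bond would be cut. Carbonate base would ionise the C2 hydroxyl of fluoro triol A6, and the alkoxide would displace fluoride from C7a, activated by the para formyl group, to give aldehyde A5.
- Merits: the ring closes at an aromatic carbon, so neither stereocentre is touched in the ring-forming step. In this respect the road is safer than the invertive epoxide opening of step 6.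
- Weak points: because C2 reacts with retention, A6 must be the anti triol, whereas osmium-catalysed syn-dihydroxylation of a trans-styrene, the obvious enantioselective entry, gives the syn relationship. The prenyl alkene of A6 would compete in any OsO4 step. The tertiary alkoxide can attack C7a to give the six-membered chroman isomer. A5 ends as an aldehyde, from which ring C would have to be built by the longer condensation route.
- Comparison: the chosen plan answers with an oxidation that is blind to the prenyl group, a substrate-controlled path to the trans relationship, and a one-step ring C construction.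

Key step: step 12

Remark on the chemistry: (+)-MIB is taken as the enantiomer of 3-exo-morpholinoisoborneol that sends a zinc-bound carbon group to the Re face of an aromatic aldehyde; the push–pull alkene of 20 and the carbinol carbon of F3 are configurationally undefined and are drawn so.

Step 1
Reactants: 1 4-bromophenol; 2 1-bromo-3-methylbut-2-ene (prenyl bromide)
Product: 3 4-bromo-2-(3-methylbut-2-enyl)phenol
Conditions: NaH, toluene, 0 °C to rt
Reagents that add atoms: none
Why: Ortho C-alkylation of a sodium phenoxide in a non-polar solvent (Claisen-type C-allylation); the tight ion pair shields oxygen, the para position is blocked by bromine, and the prenyl group should enter through its primary carbon, with O-prenyl and 2,6-diprenyl by-products removed by chromatography.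

Step 2
Reactants: 3 4-bromo-2-(3-methylbut-2-enyl)phenol
Product: 4 5-bromo-2-hydroxy-3-(3-methylbut-2-enyl)benzaldehyde
Conditions: MgCl2, Et3N, (CH2O)n, MeCN, reflux
Reagents that add atoms: formaldehyde (as paraformaldehyde), C=O
Why: Magnesium-mediated ortho-formylation (Casnati–Skattebøl); the magnesium phenoxide delivers formaldehyde to the only free ortho position and a second formaldehyde oxidises the benzylic alkoxide to the aldehyde, conditions to which the prenyl group and the bromide are inert.

Step 3
Reactants: 4 5-bromo-2-hydroxy-3-(3-methylbut-2-enyl)benzaldehyde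
Product: 5 5-bromo-2-(tert-butyldimethylsilyloxy)-3-(3-methylbut-2-enyl)benzaldehyde
Conditions: TBSCl, imidazole, DMF, rt
Reagents that add atoms: tert-butyldimethylsilyl chloride, CC(C)(C)[Si](C)(C)Cl
Why: Standard phenol silylation; the silyl ether removes the acidic proton that would destroy the organozinc reagent and can later be cleaved by fluoride under basic conditions to release the phenoxide nucleophile.

Step 4
Reactants: 5 5-bromo-2-(tert-butyldimethylsilyloxy)-3-(3-methylbut-2-enyl)benzaldehyde; 6 2-methylprop-1-enylmagnesium bromide
Product: 8 (R)-1-[5-bromo-2-(tert-butyldimethylsilyloxy)-3-(3-methylbut-2-enyl)phenyl]-3-methylbut-2-en-1-ol, via bis(2-methylprop-1-enyl)zinc 7 (not isolated)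
Conditions: 6, ZnCl2 (0.5 equiv per 6), THF, 0 °C; 1,4-dioxane, filter; then 5, (+)-MIB (10 mol %), toluene, 0 °C; aq NH4Cl
Reagents that add atoms: none
Why: Amino-alcohol-catalysed enantioselective addition of an alkenylzinc reagent to an aromatic aldehyde (Noyori–Oppolzer type); the zinc aminoalkoxide of (+)-MIB should bind aldehyde and zinc reagent in a bimetallic transition state and deliver the alkenyl group to the Re face, which gives the R carbinol. Magnesium halide is removed as its dioxane complex beforehand to suppress the uncatalysed racemic addition.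

Step 5
Reactants: 8 (R)-1-[5-bromo-2-(tert-butyldimethylsilyloxy)-3-(3-methylbut-2-enyl)phenyl]-3-methylbut-2-en-1-ol
Product: 9 (S)-[5-bromo-2-(tert-butyldimethylsilyloxy)-3-(3-methylbut-2-enyl)phenyl][(R)-3,3-dimethyloxiran-2-yl]methanol (threo epoxy alcohol)
Conditions: Ti(OiPr)4 (20 mol %), t-BuOOH, 4 Å MS, CH2Cl2, −20 °C
Reagents that add atoms: tert-butyl hydroperoxide, CC(C)(C)OO
Why: Hydroxyl-directed epoxidation with the tartrate-free Sharpless reagent; allylic 1,3-strain from the cis methyl group holds the carbinol hydrogen in the alkene plane, so the titanium-bound peroxide is delivered to the face that carries OH and the threo isomer should form (the carbinol descriptor changes from R to S only because the priorities change). The aryl prenyl alkene has no directing hydroxyl and should not react.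

Step 6
Reactants: 9 (S)-[5-bromo-2-(tert-butyldimethylsilyloxy)-3-(3-methylbut-2-enyl)phenyl][(R)-3,3-dimethyloxiran-2-yl]methanol
Product: 11 (2S,3S)-5-bromo-2-(2-hydroxypropan-2-yl)-7-(3-methylbut-2-enyl)-2,3-dihydrobenzofuran-3-ol (trans), via tetrabutylammonium phenoxide 10 (not isolated)
Conditions: TBAF, THF, 0 °C to rt; aq NH4Cl
Reagents that add atoms: none
Why: Fluoride cleaves the aryl silyl ether and the phenoxide opens the epoxide at its secondary carbon by 5-exo-tet SN2 attack with inversion, setting C2 as S and leaving C3 untouched, so the threo epoxy alcohol becomes the trans dihydrobenzofuran. Attack at the tertiary carbon (6-endo) is not expected under basic conditions.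

Step 7
Reactants: 11 (2S,3S)-5-bromo-2-(2-hydroxypropan-2-yl)-7-(3-methylbut-2-enyl)-2,3-dihydrobenzofuran-3-ol
Product: 12 (2S,3S)-5-bromo-7-(3-methylbut-2-enyl)-3-(triethylsilyloxy)-2-[2-(triethylsilyloxy)propan-2-yl]-2,3-dihydrobenzofuran
Conditions: TESOTf, 2,6-lutidine, CH2Cl2, −78 to 0 °C
Reagents that add atoms: triethylsilyl trifluoromethanesulfonate, CC[Si](CC)(CC)OS(=O)(=O)C(F)(F)F
Why: Silyl triflate with a hindered base silylates the secondary and the tertiary alcohol; triethylsilyl ethers withstand amines, carbonate and zerovalent palladium and are removed by fluoride at the end.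

Step 8
Reactants: 12 (2S,3S)-5-bromo-7-(3-methylbut-2-enyl)-3-(triethylsilyloxy)-2-[2-(triethylsilyloxy)propan-2-yl]-2,3-dihydrobenzofuran; 13 ethynyltrimethylsilane (trimethylsilylacetylene)
Product: 14 (2S,3S)-7-(3-methylbut-2-enyl)-3-(triethylsilyloxy)-2-[2-(triethylsilyloxy)propan-2-yl]-5-[(trimethylsilyl)ethynyl]-2,3-dihydrobenzofuran
Conditions: PdCl2(PhCN)2 (3 mol %), P(t-Bu)3 (6 mol %), CuI (2 mol %), i-Pr2NH, 1,4-dioxane, rt
Reagents that add atoms: none
Why: Sonogashira coupling; the electron-rich tri-tert-butylphosphine ligand lets zerovalent palladium add to the electron-rich, unhindered aryl bromide at room temperature, and silyl ethers and the prenyl alkene are spectators.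

Step 9
Reactants: 14 (2S,3S)-7-(3-methylbut-2-enyl)-3-(triethylsilyloxy)-2-[2-(triethylsilyloxy)propan-2-yl]-5-[(trimethylsilyl)ethynyl]-2,3-dihydrobenzofuran
Product: 15 (2S,3S)-5-ethynyl-7-(3-methylbut-2-enyl)-3-(triethylsilyloxy)-2-[2-(triethylsilyloxy)propan-2-yl]-2,3-dihydrobenzofuran
Conditions: K2CO3 (cat.), MeOH–THF, rt
Reagents that add atoms: none
Why: Methoxide-induced protodesilylation of the alkynylsilane; the C(sp)–Si bond is cleaved far faster than the triethylsilyl ethers of a secondary and a tertiary alcohol.

Step 10
Reactants: 16 benzene-1,3,5-triol (phloroglucinol)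
Product: 17 3,5-bis(methoxymethoxy)phenol
Conditions: MOMCl (2 equiv), i-Pr2NEt, CH2Cl2–DMF, 0 °C to rt
Reagents that add atoms: chloromethyl methyl ether, COCCl
Why: O-alkylation of the phenol with an α-chloro ether; with two equivalents the bis-ether is the main component of a statistical mixture and is separated from the mono- and tris-ethers.

Step 11
Reactants: 17 3,5-bis(methoxymethoxy)phenol
Product: 18 2-iodo-3,5-bis(methoxymethoxy)phenol
Conditions: I2 (1.0 equiv), NaHCO3, THF–H2O, 0 °C
Reagents that add atoms: iodine, II
Why: Electrophilic iodination of the phenoxide under bicarbonate buffering, which keeps the MOM ethers intact; attack is expected ortho to the free hydroxyl, as with resorcinols, and not at the more crowded position between the two MOM ethers.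

Step 12
Reactants: 18 2-iodo-3,5-bis(methoxymethoxy)phenol; 15 (2S,3S)-5-ethynyl-7-(3-methylbut-2-enyl)-3-(triethylsilyloxy)-2-[2-(triethylsilyloxy)propan-2-yl]-2,3-dihydrobenzofuran
Product: 21 2-[(2S,3S)-7-(3-methylbut-2-enyl)-3-(triethylsilyloxy)-2-[2-(triethylsilyloxy)propan-2-yl]-2,3-dihydrobenzofuran-5-yl]-5,7-bis(methoxymethoxy)-4H-chromen-4-one, via ortho-hydroxyaryl ynone 19 (not isolated), via diethylamino enone 20 (not isolated)
Conditions: PdCl2(dppf) (5 mol %), CO (10 bar), Et2NH, 100 °C
Reagents that add atoms: carbon monoxide, [C-]#[O+]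
Why: This is the known palladium-catalysed carbonylative annulation of ortho-iodophenols with terminal alkynes in a secondary amine. PdCl2(dppf) is reduced in the flask to zerovalent palladium, which adds to the C–I bond of 18; CO insertion gives an aroylpalladium species that couples with alkyne 15 (deprotonated by Et2NH) to give ynone 19, forming C4a–C4 and C4–C3. Et2NH then adds to the ynone to give enaminone 20, and the phenol attacks its β-carbon and expels the amine, forming O1–C2. Ring C thus closes in the 6-endo mode: 6-endo-dig with respect to the ynone, 6-endo-trig addition–elimination with respect to 20. No stereocentre is formed, and C2 and C3 of ring B are remote silyl-protected centres that cannot epimerise under these basic conditions. Two selectivities are needed: carbonylative over direct coupling, secured by CO pressure and the absence of copper so that CO insertion precedes alkyne transfer; and flavone over aurone closure, secured by the amine, which turns the ynone into 20, whose β-carbon is the only electrophilic site left for the phenol. The iodine of 18 lies between the free hydroxyl and a MOM ether, so only the 5,7-dioxygenated flavone can result, and the MOM and triethylsilyl ethers and the prenyl alkene are inert to amine, CO and zerovalent palladium.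

Step 13
Reactants: 21 2-[(2S,3S)-7-(3-methylbut-2-enyl)-3-(triethylsilyloxy)-2-[2-(triethylsilyloxy)propan-2-yl]-2,3-dihydrobenzofuran-5-yl]-5,7-bis(methoxymethoxy)-4H-chromen-4-one
Product: 23 5,7-dihydroxy-2-[(2S,3S)-7-(3-methylbut-2-enyl)-3-(triethylsilyloxy)-2-[2-(triethylsilyloxy)propan-2-yl]-2,3-dihydrobenzofuran-5-yl]-4H-chromen-4-one, via bis(trimethylsilyl) aryl ether 22 (not isolated)
Conditions: TMSOTf, 2,2'-bipyridyl, MeCN, 0 °C to rt; then H2O
Reagents that add atoms: none
Why: Non-protic cleavage of aromatic MOM ethers with a silyl triflate buffered by 2,2'-bipyridyl; the acetal carbon is transferred to the bipyridyl nitrogen, the phenols emerge as trimethylsilyl ethers 22, and water hydrolyses these and the N-methoxymethyl salt. No Brønsted acid is present, which should spare the triethylsilyl ethers and the ionisable benzylic C3–O bond.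

Step 14
Reactants: 23 5,7-dihydroxy-2-[(2S,3S)-7-(3-methylbut-2-enyl)-3-(triethylsilyloxy)-2-[2-(triethylsilyloxy)propan-2-yl]-2,3-dihydrobenzofuran-5-yl]-4H-chromen-4-one
Product: 24 2-[(2S,3S)-3-hydroxy-2-(2-hydroxypropan-2-yl)-7-(3-methylbut-2-enyl)-2,3-dihydrobenzofuran-5-yl]-5,7-dihydroxy-4H-chromen-4-one (target)
Conditions: TBAF, AcOH (1:1), THF, 0 °C to rt
Reagents that add atoms: none
Why: Fluoride-induced desilylation of both triethylsilyl ethers; acetic acid buffers the phenoxides, and the near-neutral medium touches neither the benzylic carbinol nor the prenyl alkene, so C2 and C3 should stay as set in steps 4 to 6.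

## Compound list

1 | 4-bromophenol | Oc1ccc(Br)cc1 | starting material
2 | 1-bromo-3-methylbut-2-ene (prenyl bromide) | CC(C)=CCBr | starting material
3 | 4-bromo-2-(3-methylbut-2-enyl)phenol | CC(C)=CCc1cc(Br)ccc1O | intermediate
4 | 5-bromo-2-hydroxy-3-(3-methylbut-2-enyl)benzaldehyde | CC(C)=CCc1cc(Br)cc(C=O)c1O | intermediate
5 | 5-bromo-2-(tert-butyldimethylsilyloxy)-3-(3-methylbut-2-enyl)benzaldehyde | CC(C)=CCc1cc(Br)cc(C=O)c1O[Si](C)(C)C(C)(C)C | intermediate
6 | 2-methylprop-1-enylmagnesium bromide | CC(C)=C[Mg]Br | starting material
7 | bis(2-methylprop-1-enyl)zinc | CC(C)=C[Zn]C=C(C)C | intermediate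
8 | (R)-1-[5-bromo-2-(tert-butyldimethylsilyloxy)-3-(3-methylbut-2-enyl)phenyl]-3-methylbut-2-en-1-ol | CC(C)=CCc1cc(Br)cc([C@H](O)C=C(C)C)c1O[Si](C)(C)C(C)(C)C | intermediate
9 | (S)-[5-bromo-2-(tert-butyldimethylsilyloxy)-3-(3-methylbut-2-enyl)phenyl][(R)-3,3-dimethyloxiran-2-yl]methanol | CC(C)=CCc1cc(Br)cc([C@H](O)[C@H]2OC2(C)C)c1O[Si](C)(C)C(C)(C)C | intermediate
10 | tetrabutylammonium 4-bromo-2-[(S)-[(R)-3,3-dimethyloxiran-2-yl](hydroxy)methyl]-6-(3-methylbut-2-enyl)phenoxide | CC(C)=CCc1cc(Br)cc([C@H](O)[C@H]2OC2(C)C)c1[O-].CCCC[N+](CCCC)(CCCC)CCCC | intermediate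
11 | (2S,3S)-5-bromo-2-(2-hydroxypropan-2-yl)-7-(3-methylbut-2-enyl)-2,3-dihydrobenzofuran-3-ol | CC(C)=CCc1cc(Br)cc2c1O[C@H](C(C)(C)O)[C@H]2O | intermediate
12 | (2S,3S)-5-bromo-7-(3-methylbut-2-enyl)-3-(triethylsilyloxy)-2-[2-(triethylsilyloxy)propan-2-yl]-2,3-dihydrobenzofuran | CC(C)=CCc1cc(Br)cc2c1O[C@H](C(C)(C)O[Si](CC)(CC)CC)[C@H]2O[Si](CC)(CC)CC | intermediate
13 | ethynyltrimethylsilane | C#C[Si](C)(C)C | starting material
14 | (2S,3S)-7-(3-methylbut-2-enyl)-3-(triethylsilyloxy)-2-[2-(triethylsilyloxy)propan-2-yl]-5-[(trimethylsilyl)ethynyl]-2,3-dihydrobenzofuran | CC(C)=CCc1cc(C#C[Si](C)(C)C)cc2c1O[C@H](C(C)(C)O[Si](CC)(CC)CC)[C@H]2O[Si](CC)(CC)CC | intermediate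
15 | (2S,3S)-5-ethynyl-7-(3-methylbut-2-enyl)-3-(triethylsilyloxy)-2-[2-(triethylsilyloxy)propan-2-yl]-2,3-dihydrobenzofuran | CC(C)=CCc1cc(C#C)cc2c1O[C@H](C(C)(C)O[Si](CC)(CC)CC)[C@H]2O[Si](CC)(CC)CC | intermediate
16 | benzene-1,3,5-triol (phloroglucinol) | Oc1cc(O)cc(O)c1 | starting material
17 | 3,5-bis(methoxymethoxy)phenol | COCOc1cc(O)cc(OCOC)c1 | intermediate
18 | 2-iodo-3,5-bis(methoxymethoxy)phenol | COCOc1cc(O)c(I)c(OCOC)c1 | intermediate
19 | 1-[2-hydroxy-4,6-bis(methoxymethoxy)phenyl]-3-[(2S,3S)-7-(3-methylbut-2-enyl)-3-(triethylsilyloxy)-2-[2-(triethylsilyloxy)propan-2-yl]-2,3-dihydrobenzofuran-5-yl]prop-2-yn-1-one | CC(C)=CCc1cc(C#CC(=O)c3c(O)cc(OCOC)cc3OCOC)cc2c1O[C@H](C(C)(C)O[Si](CC)(CC)CC)[C@H]2O[Si](CC)(CC)CC | intermediate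
20 | 3-(diethylamino)-1-[2-hydroxy-4,6-bis(methoxymethoxy)phenyl]-3-[(2S,3S)-7-(3-methylbut-2-enyl)-3-(triethylsilyloxy)-2-[2-(triethylsilyloxy)propan-2-yl]-2,3-dihydrobenzofuran-5-yl]prop-2-en-1-one | CC(C)=CCc1cc(C(=CC(=O)c3c(O)cc(OCOC)cc3OCOC)N(CC)CC)cc2c1O[C@H](C(C)(C)O[Si](CC)(CC)CC)[C@H]2O[Si](CC)(CC)CC | intermediate
21 | 2-[(2S,3S)-7-(3-methylbut-2-enyl)-3-(triethylsilyloxy)-2-[2-(triethylsilyloxy)propan-2-yl]-2,3-dihydrobenzofuran-5-yl]-5,7-bis(methoxymethoxy)-4H-chromen-4-one | CC(C)=CCc1cc(-c2cc(=O)c3c(OCOC)cc(OCOC)cc3o2)cc2c1O[C@H](C(C)(C)O[Si](CC)(CC)CC)[C@H]2O[Si](CC)(CC)CC | intermediate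
22 | 2-[(2S,3S)-7-(3-methylbut-2-enyl)-3-(triethylsilyloxy)-2-[2-(triethylsilyloxy)propan-2-yl]-2,3-dihydrobenzofuran-5-yl]-5,7-bis(trimethylsilyloxy)-4H-chromen-4-one | CC(C)=CCc1cc(-c2cc(=O)c3c(O[Si](C)(C)C)cc(O[Si](C)(C)C)cc3o2)cc2c1O[C@H](C(C)(C)O[Si](CC)(CC)CC)[C@H]2O[Si](CC)(CC)CC | intermediate
23 | 5,7-dihydroxy-2-[(2S,3S)-7-(3-methylbut-2-enyl)-3-(triethylsilyloxy)-2-[2-(triethylsilyloxy)propan-2-yl]-2,3-dihydrobenzofuran-5-yl]-4H-chromen-4-one | CC(C)=CCc1cc(-c2cc(=O)c3c(O)cc(O)cc3o2)cc2c1O[C@H](C(C)(C)O[Si](CC)(CC)CC)[C@H]2O[Si](CC)(CC)CC | intermediate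
24 | 2-[(2S,3S)-3-hydroxy-2-(2-hydroxypropan-2-yl)-7-(3-methylbut-2-enyl)-2,3-dihydrobenzofuran-5-yl]-5,7-dihydroxy-4H-chromen-4-one | CC(C)=CCc1cc(-c2cc(=O)c3c(O)cc(O)cc3o2)cc2c1O[C@H](C(C)(C)O)[C@H]2O | target

## Step count and least certain steps

Total: 14 steps. Longest linear sequence: 12 steps (steps 1 to 9, then 12, 13 and 14); the iodophenol branch has 2 steps (10 and 11).

**Step 12 (key step).** Oxidative addition to the electron-rich iodide flanked by two oxygen substituents may be slow, which gives time for non-carbonylative coupling of the alkyne followed by closure to a 2-arylbenzofuran; closure of the ynone through the five-membered mode is the second risk if amine addition lags. The fallback builds the same ynone without palladium and sets out from 15. 2,4,6-Trihydroxybenzaldehyde F1 is converted with MOMCl and i-Pr2NEt into the hydrogen-bonded mono-phenol 2-hydroxy-4,6-bis(methoxymethoxy)benzaldehyde F2. Its phenol is deprotonated with i-PrMgCl, and the lithium acetylide of 15 (n-BuLi, THF, −78 °C) is added to give the propargylic alcohol 1-[2-hydroxy-4,6-bis(methoxymethoxy)phenyl]-3-[(2S,3S)-7-(3-methylbut-2-enyl)-3-(triethylsilyloxy)-2-[2-(triethylsilyloxy)propan-2-yl]-2,3-dihydrobenzofuran-5-yl]prop-2-yn-1-ol F3. Oxidation with MnO2 gives ynone 19, where the fallback rejoins the route: 19 is now isolated and closed with Et2NH in ethanol through 20 to 21.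

**Step 4.** Enantioselection may be incomplete, because the zinc reagent is made from a Grignard reagent and traces of magnesium halide open a racemic background addition, and because a β,β-disubstituted alkenyl group may transfer slowly. The fallback sets out from 5. Divinylzinc, which can be distilled free of salts and is an established partner of aromatic aldehydes under amino-alcohol catalysis, is added with (+)-MIB to give (R)-1-[5-bromo-2-(tert-butyldimethylsilyloxy)-3-(3-methylbut-2-enyl)phenyl]prop-2-en-1-ol F4. Cross-metathesis with 2-methyl-2-butene and the second-generation Grubbs catalyst RuCl2(=CHPh)(H2IMes)(PCy3) then installs the two methyl groups and returns to 8; exchange at the aryl prenyl alkene is degenerate.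

**Step 11.** Iodination may take place para to the hydroxyl, between the two MOM ethers, or twice, because all three free ring positions are activated. The fallback removes the regiochemical question and sets out from 16. Phloroglucinol itself, whose three ring positions are equivalent, is iodinated (I2, NaHCO3, water) to 2-iodobenzene-1,3,5-triol F5 and peracetylated (Ac2O, pyridine) to 2-iodobenzene-1,3,5-triyl triacetate F6. In the carbonylative annulation with 15 the acetates are cleaved by Et2NH in the flask (the iodophenol acetate variant of the same reaction), and since both oxygens ortho to iodine are equivalent only one flavone can form. The route is rejoined at 23, with steps 10, 11 and 13 bypassed.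

**Step 13.** The silyl triflate may activate the benzylic C3 silyl ether; heterolysis of that C–O bond, assisted by the ring oxygen through C7a, would erode the configuration at C3 or lead to elimination, and the 7-MOM ether may be cleaved incompletely. The fallback avoids any Lewis acid at the end and sets out from 16. Bis-silylation (TBSCl, imidazole) gives 3,5-bis(tert-butyldimethylsilyloxy)phenol F7, and iodination as in step 11 gives 2-iodo-3,5-bis(tert-butyldimethylsilyloxy)phenol F8. Annulation with 15 as in step 12 gives 5,7-bis(tert-butyldimethylsilyloxy)-2-[(2S,3S)-7-(3-methylbut-2-enyl)-3-(triethylsilyloxy)-2-[2-(triethylsilyloxy)propan-2-yl]-2,3-dihydrobenzofuran-5-yl]-4H-chromen-4-one F9. One treatment with TBAF and AcOH removes all four silyl groups and rejoins the route at 24.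

## Further compounds

F1 | step 12 | 2,4,6-trihydroxybenzaldehyde | O=Cc1c(O)cc(O)cc1O
F2 | step 12 | 2-hydroxy-4,6-bis(methoxymethoxy)benzaldehyde | COCOc1cc(O)c(C=O)c(OCOC)c1
F3 | step 12 | 1-[2-hydroxy-4,6-bis(methoxymethoxy)phenyl]-3-[(2S,3S)-7-(3-methylbut-2-enyl)-3-(triethylsilyloxy)-2-[2-(triethylsilyloxy)propan-2-yl]-2,3-dihydrobenzofuran-5-yl]prop-2-yn-1-ol (both carbinol epimers) | CC(C)=CCc1cc(C#CC(O)c3c(O)cc(OCOC)cc3OCOC)cc2c1O[C@H](C(C)(C)O[Si](CC)(CC)CC)[C@H]2O[Si](CC)(CC)CC
F4 | step 4 | (R)-1-[5-bromo-2-(tert-butyldimethylsilyloxy)-3-(3-methylbut-2-enyl)phenyl]prop-2-en-1-ol | CC(C)=CCc1cc(Br)cc([C@H](O)C=C)c1O[Si](C)(C)C(C)(C)C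
F5 | step 11 | 2-iodobenzene-1,3,5-triol | Oc1cc(O)c(I)c(O)c1
F6 | step 11 | 2-iodobenzene-1,3,5-triyl triacetate | CC(=O)Oc1cc(OC(C)=O)c(I)c(OC(C)=O)c1
F7 | step 13 | 3,5-bis(tert-butyldimethylsilyloxy)phenol | CC(C)(C)[Si](C)(C)Oc1cc(O)cc(O[Si](C)(C)C(C)(C)C)c1
F8 | step 13 | 2-iodo-3,5-bis(tert-butyldimethylsilyloxy)phenol | CC(C)(C)[Si](C)(C)Oc1cc(O)c(I)c(O[Si](C)(C)C(C)(C)C)c1
F9 | step 13 | 5,7-bis(tert-butyldimethylsilyloxy)-2-[(2S,3S)-7-(3-methylbut-2-enyl)-3-(triethylsilyloxy)-2-[2-(triethylsilyloxy)propan-2-yl]-2,3-dihydrobenzofuran-5-yl]-4H-chromen-4-one | CC(C)=CCc1cc(-c2cc(=O)c3c(O[Si](C)(C)C(C)(C)C)cc(O[Si](C)(C)C(C)(C)C)cc3o2)cc2c1O[C@H](C(C)(C)O[Si](CC)(CC)CC)[C@H]2O[Si](CC)(CC)CC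
A1 | alternative 1 | (2S,3S)-7-bromo-3-(tert-butyldimethylsilyloxy)-2-(2-hydroxypropan-2-yl)-2,3-dihydrobenzofuran-5-carbaldehyde | Brc1cc(C=O)cc2c1O[C@H](C(C)(C)O)[C@H]2O[Si](C)(C)C(C)(C)C
A2 | alternative 1 | (3R,4S)-8-bromo-4-(tert-butyldimethylsilyloxy)-6-formyl-2,2-dimethyl-3,4-dihydro-2H-chromen-3-yl methanesulfonate | Brc1cc(C=O)cc2c1OC(C)(C)[C@H](OS(C)(=O)=O)[C@H]2O[Si](C)(C)C(C)(C)C
A3 | alternative 2 | 1-[(2S,3R)-5-bromo-3-hydroxy-7-(3-methylbut-2-enyl)-2,3-dihydrobenzofuran-2-yl]ethanone (cis) | CC(C)=CCc1cc(Br)cc2c1O[C@H](C(C)=O)[C@@H]2O
A4 | alternative 2 | 1-[4-bromo-2-formyl-6-(3-methylbut-2-enyl)phenoxy]propan-2-one | CC(C)=CCc1cc(Br)cc(C=O)c1OCC(C)=O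
A5 | alternative 3 | (2S,3S)-3-hydroxy-2-(2-hydroxypropan-2-yl)-7-(3-methylbut-2-enyl)-2,3-dihydrobenzofuran-5-carbaldehyde | CC(C)=CCc1cc(C=O)cc2c1O[C@H](C(C)(C)O)[C@H]2O
A6 | alternative 3 | 4-fluoro-3-[(1S,2S)-1,2,3-trihydroxy-3-methylbutyl]-5-(3-methylbut-2-enyl)benzaldehyde | CC(C)=CCc1cc(C=O)cc([C@H](O)[C@H](O)C(C)(C)O)c1F
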